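The runs stem from a simulated flask with constants of no real substance, and the scatter is random.

How far does the partner carry the substrate before the substrate stalls, and what then holds most of the substrate at the end of Tuesday's and of Thursday's?

| setting | dawn | dusk | Tuesday's | Thursday's |
|---|---|---|---|---|
| substrate | 0.10 M | 0.10 M | 0.10 M | 0.10 M |
| partner | 0.99 equiv | 4.8 equiv | 0.800 equiv | 4.00 equiv |
| remark | run made earlier | run made earlier |  |  |
| time |  |  | 5.0 d | 5.0 d |

| run | time / d | mono adduct / % | substrate / % |
|---|---|---|---|
| dawn | 0.500 | 42.0 | 43.7 |
| dawn | 1.04 | 42.5 | 43.4 |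
| dawn | 1.67 | 41.8 | 44.2 |
| dawn | 2.08 | 39.8 | 42.0 |
| dawn | 2.50 | 39.3 | 43.0 |
| dawn | 3.00 | 39.3 | 42.8 |
| dawn | 4.00 | 36.4 | 43.7 |
| dusk | 0.208 | 7.5 | 0 |
| dusk | 0.500 | 5.2 | 0 |
| dusk | 1.04 | 3.7 | 0.7 |
| dusk | 1.67 | 4.4 | 0 |
| dusk | 2.00 | 5.1 | 0 |
| dusk | 3.00 | 3.4 | 0 |
| dusk | 4.00 | 4.1 | 0 |

(readings scatter by 1 percentage point)

- steps that have been proposed: partner -> decomposed reagent; partner + bis adduct -> triple product + by-product; partner + mono adduct -> bis adduct + by-product; mono adduct -> over-reaction product; substrate + partner -> mono adduct + by-product

- which of these holds the largest part of the substrate at the end of Tuesday's (substrate / triple product / bis adduct / mono adduct)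
- which of these holds the largest part of the substrate at the end of Thursday's (substrate / triple product / bis adduct / mono adduct)
- amount of mono adduct at the end of Tuesday's, in percent of the substrate charged

1. Follow one rate, r = −d ln c_substrate/dt. For substrate + partner → mono adduct + by-product, r is a pseudo-first-order coefficient, proportional to c_partner.

2. In the dawn run r averages 1.66 d⁻¹ over the first 0.500 d. After that the substrate readings stay between 42.0% and 44.2%, so r is zero within the scatter. The substrate's own fall slows the absolute rate by a factor of 2.29; you must put the remaining slowing on c_partner.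

3. Replace the curve of r by its mean: mean r times duration is −ln of the stalled substrate fraction. The last substrate reading of the dawn run gives 0.836 per equivalent of partner, the stall exposure per equivalent, at 0.10 M substrate. As a check, the dusk charge then gives 1.81%, above the substrate readings of the dusk run, which stand between 0% and 0.7%, so at that charge the reckoning lies high by up to 1.8 percentage points.

4. My reckoning for Tuesday's is 51.2% substrate, more than the remaining 48.8%, so substrate leads. For Thursday's it gives 3.53%, so substrate is out of front, but the exposure does not rank the adducts.

5. The forecast says substrate for Tuesday's with 32% mono adduct, and triple product for Thursday's: “triple probably still leads bis, though less certainly”.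

6. The flask gives substrate in front in Tuesday's, with 31.9% mono adduct. In Thursday's, bis adduct leads with 54.6%, against 32.7% triple product.

    partner → decomposed reagent (k = 7.70 × 10⁻⁵ s⁻¹)
    partner + bis adduct → triple product + by-product (k = 3.70 × 10⁻⁴ L mol⁻¹ s⁻¹)
    partner + mono adduct → bis adduct + by-product (k = 0.00120 L mol⁻¹ s⁻¹)
    mono adduct → over-reaction product (k = 5.10 × 10⁻⁷ s⁻¹)
    substrate + partner → mono adduct + by-product (k = 0.00220 L mol⁻¹ s⁻¹)

7. In Tuesday's the midpoint of the turnover of substrate + partner falls at 0.579 h, far earlier than the end at 5.0 d, and the exposure's 51.2% stands against 51.8% substrate in the flask. For the same flask with 1.40 equiv of partner, the exposure gives 31.0% substrate, and that flask holds 28.6%.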